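**Retrosynthetic overview**

1. Target 32 ⇐ desilylation of 31; the five-membered O-ring is closed last by intramolecular Friedel–Crafts formation of C6–C8″ in aryl ketal 30; 30 ⇐ SN2′ union (O5–C8a″) of quinone monoketal 18 with phenol 29.
2. 18 ⇐ oxidative dearomatisation of phenol 17; 17 and 29 are the C4 epimers of one flavan (4-silyloxy-5-hydroxy-7,8-dimethoxyflavan), so one benzannulation serves both halves.
3. Each flavan A ring ⇐ Moore ring expansion of a 4-(dihydropyran-6-yl)-3,4-dimethoxycyclobutenone (14, 26): 4π opening to a dienylketene, then 6π closure of the C5–C4a bond; cyclobutenone ⇐ 6-lithiodihydropyran + methyl semisquarate 11.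
4. Enabling feature: the carbocycle C4a″–C5″–C6″–C7″–C8″–C8a″ is a masked 2-methoxyhydroquinone (C5″=O para to the quaternary C8″–OMe, oxygen also on C7″ and C8a″); the aromatic ring C4a–C8a of the chromanol half has the same 5-O/7-OMe/8-OMe pattern.
5. Ring order: dihydropyran (δ-lactone from a chiral-pool β-hydroxy ester, C4 set anti or syn by directed reduction) → A-ring carbocycle (Moore) → dearomatisation → O5–C8a″ ketal → dihydrobenzofuran ring.

Key step: step 8

Remark: atom numbers are flavan numbers, plain for the chroman-4-ol half and double-primed for the dearomatised half; dione 11 is not assumed to be purchasable and is made in step 6.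

**Route**

Step 1
Reactants: 1 ethyl (S)-3-hydroxy-3-phenylpropanoate; 2 tert-butyl acetate
Product: 3 tert-butyl (S)-5-hydroxy-3-oxo-5-phenylpentanoate
Conditions: 2 (4 equiv), LiN(iPr)2, THF, −78 °C; then 1, −78 → −20 °C; aq NH4Cl
Reagents that add atoms: none
Why: Crossed Claisen condensation of excess lithium tert-butyl acetate enolate with the β-hydroxy ester (as its alkoxide) is a standard chain extension that should leave the benzylic stereocentre untouched.

Step 2
Reactants: 3 tert-butyl (S)-5-hydroxy-3-oxo-5-phenylpentanoate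
Product: 5 (4S,6S)-4-hydroxy-6-phenyltetrahydro-2H-pyran-2-one, via anti-diol ester 4 (not isolated)
Conditions: Me4NBH(OAc)3, MeCN/AcOH, −30 °C; then TFA, CH2Cl2, 0 °C → rt
Reagents that add atoms: none
Why: Evans–Saksena reduction delivers hydride intramolecularly from the C5 alkoxyborohydride through a chair to give the 3,5-anti diol (new C3 centre, later C4″), and acid then cleaves the tert-butyl ester and closes the δ-lactone with hydroxyl and phenyl cis.

Step 3
Reactants: 5 (4S,6S)-4-hydroxy-6-phenyltetrahydro-2H-pyran-2-one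
Product: 6 (4S,6S)-4-(tert-butyldimethylsilyloxy)-6-phenyltetrahydro-2H-pyran-2-one
Conditions: TBSCl, imidazole, DMF, rt
Reagents that add atoms: tert-butyldimethylsilyl chloride CC(C)(C)[Si](C)(C)Cl
Why: Standard silylation of a secondary alcohol under conditions too mild for β-elimination of the lactone.

Step 4
Reactants: 6 (4S,6S)-4-(tert-butyldimethylsilyloxy)-6-phenyltetrahydro-2H-pyran-2-one
Product: 7 (2S,4S)-4-(tert-butyldimethylsilyloxy)-2-phenyl-3,4-dihydro-2H-pyran-6-yl diphenyl phosphate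
Conditions: KN(SiMe3)2 added to 6 and (PhO)2P(O)Cl, HMPA, THF, −78 °C
Reagents that add atoms: diphenyl chlorophosphate O=P(Cl)(Oc1ccccc1)Oc1ccccc1
Why: O-phosphorylation of the potassium lactone enolate (cyclic ketene acetal phosphate formation after Nicolaou), with in situ trapping so that the enolate is captured before it can expel the β-silyloxy group.

Step 5
Reactants: 7 (2S,4S)-4-(tert-butyldimethylsilyloxy)-2-phenyl-3,4-dihydro-2H-pyran-6-yl diphenyl phosphate
Product: 8 tert-butyldimethyl{[(2S,4S)-2-phenyl-6-(trimethylstannyl)-3,4-dihydro-2H-pyran-4-yl]oxy}silane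
Conditions: Me3SnSnMe3, Pd(PPh3)4 (5 mol %), LiCl, THF, 65 °C
Reagents that add atoms: hexamethylditin C[Sn](C)(C)[Sn](C)(C)C
Why: Palladium-catalysed Stille-type stannylation of the ketene acetal phosphate gives the α-alkoxyvinylstannane without any strong base.

Step 6
Reactants: 9 3,4-dimethoxycyclobut-3-ene-1,2-dione (dimethyl squarate)
Product: 11 3-methoxycyclobut-3-ene-1,2-dione, via hydroxycyclobutenone 10 (not isolated)
Conditions: LiAlH(OtBu)3, THF, −78 °C; then 6 M HCl, CH2Cl2, rt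
Reagents that add atoms: water O
Why: Mono-reduction of the squarate followed by acid-induced allylic transposition (loss of the carbinol oxygen, addition of water to the resulting oxocarbenium carbon, loss of methanol) is the Liebeskind route to semisquarates.

Step 7
Reactants: 8 tert-butyldimethyl{[(2S,4S)-2-phenyl-6-(trimethylstannyl)-3,4-dihydro-2H-pyran-4-yl]oxy}silane; 11 3-methoxycyclobut-3-ene-1,2-dione
Product: 14 4-[(2S,4S)-4-(tert-butyldimethylsilyloxy)-2-phenyl-3,4-dihydro-2H-pyran-6-yl]-3,4-dimethoxycyclobut-2-en-1-one, via 6-lithiodihydropyran 12 (not isolated), via lithium alkoxide 13 (not isolated)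
Conditions: MeLi, THF, −78 °C; then 11, −78 °C; then MeOTf, −78 → −20 °C
Reagents that add atoms: methyl trifluoromethanesulfonate COS(=O)(=O)C(F)(F)F
Why: Tin–lithium exchange gives the α-alkoxyvinyllithium without touching the benzylic C2–H, it adds to the more electrophilic carbonyl of 11 (the one flanking the methoxy-bearing carbon, the other being a vinylogous ester) and the alkoxide is methylated in situ; the new ring stereocentre forms as a mixture that step 8 erases.

Step 8
Reactants: 14 4-[(2S,4S)-4-(tert-butyldimethylsilyloxy)-2-phenyl-3,4-dihydro-2H-pyran-6-yl]-3,4-dimethoxycyclobut-2-en-1-one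
Product: 17 (2S,4S)-4-(tert-butyldimethylsilyloxy)-7,8-dimethoxy-2-phenylchroman-5-ol, via dienylketene 15 (not isolated), via cyclohexadienone 16 (not isolated)
Conditions: toluene (degassed), 110 °C
Reagents that add atoms: none
Why: Thermal conrotatory 4π opening cleaves the C1–C4 bond of the cyclobutenone, the C4 methoxy group rotating outward so that the dihydropyranyl group lies cis to the ketene in 15. Disrotatory 6π electrocyclisation then joins the ketene carbon (future C5″, the enone carbonyl carbon of the target) to C5 of the dihydropyran (future C4a″), which closes the six-membered carbocycle, and tautomerisation of 16 gives phenol 17. The closest known reaction is the Moore ring expansion of 4-alkenyl-4-alkoxycyclobutenones to 4-alkoxyphenols. No stereocentre is created: C2″ and C4″ are bystanders and the epimeric cyclobutenone carbon becomes sp2. The step needs outward rotation of the alkoxy group (reliable for a donor at C4) and a single cyclisation terminus (the dihydropyran C5 is the only alkene carbon in reach); the pattern 5-OH, 6-H, 7-OMe, 8-OMe is fixed by the carbonyl attacked in step 7.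

Step 9
Reactants: 17 (2S,4S)-4-(tert-butyldimethylsilyloxy)-7,8-dimethoxy-2-phenylchroman-5-ol
Product: 18 (2S,4S)-4-(tert-butyldimethylsilyloxy)-7,8,8-trimethoxy-2-phenyl-3,4-dihydro-2H-chromen-5(8H)-one
Conditions: PhI(OAc)2, MeOH, 0 °C; NaHCO3 work-up
Reagents that add atoms: methanol CO
Why: Oxidative dearomatisation of a p-methoxyphenol with the trivalent iodine reagent, methanol attacking the para carbon C8″, is the standard route to a quinone monoketal and creates no stereocentre.

Step 10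
Reactants: 3 tert-butyl (S)-5-hydroxy-3-oxo-5-phenylpentanoate
Product: 20 (4R,6S)-4-hydroxy-6-phenyltetrahydro-2H-pyran-2-one, via syn-diol ester 19 (not isolated)
Conditions: Et2BOMe, NaBH4, THF/MeOH, −78 °C; then TFA, CH2Cl2, 0 °C → rt
Reagents that add atoms: none
Why: Narasaka–Prasad reduction (axial hydride attack on the six-membered boron chelate) gives the 3,5-syn diol, whose C3 centre becomes C4 of the chromanol half, and lactonisation gives the 4,6-trans lactone.

Step 11
Reactants: 20 (4R,6S)-4-hydroxy-6-phenyltetrahydro-2H-pyran-2-one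
Product: 21 (4R,6S)-4-(tert-butyldimethylsilyloxy)-6-phenyltetrahydro-2H-pyran-2-one
Conditions: TBSCl, imidazole, DMF, rt
Reagents that add atoms: tert-butyldimethylsilyl chloride CC(C)(C)[Si](C)(C)Cl
Why: Standard silylation, as in step 3.

Step 12
Reactants: 21 (4R,6S)-4-(tert-butyldimethylsilyloxy)-6-phenyltetrahydro-2H-pyran-2-one
Product: 22 (2S,4R)-4-(tert-butyldimethylsilyloxy)-2-phenyl-3,4-dihydro-2H-pyran-6-yl diphenyl phosphate
Conditions: KN(SiMe3)2 added to 21 and (PhO)2P(O)Cl, HMPA, THF, −78 °C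
Reagents that add atoms: diphenyl chlorophosphate O=P(Cl)(Oc1ccccc1)Oc1ccccc1
Why: Ketene acetal phosphate formation as in step 4, again with in situ trapping of the enolate.

Step 13
Reactants: 22 (2S,4R)-4-(tert-butyldimethylsilyloxy)-2-phenyl-3,4-dihydro-2H-pyran-6-yl diphenyl phosphate
Product: 23 tert-butyldimethyl{[(2S,4R)-2-phenyl-6-(trimethylstannyl)-3,4-dihydro-2H-pyran-4-yl]oxy}silane
Conditions: Me3SnSnMe3, Pd(PPh3)4 (5 mol %), LiCl, THF, 65 °C
Reagents that add atoms: hexamethylditin C[Sn](C)(C)[Sn](C)(C)C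
Why: Palladium-catalysed stannylation as in step 5.

Step 14
Reactants: 23 tert-butyldimethyl{[(2S,4R)-2-phenyl-6-(trimethylstannyl)-3,4-dihydro-2H-pyran-4-yl]oxy}silane; 11 3-methoxycyclobut-3-ene-1,2-dione
Product: 26 4-[(2S,4R)-4-(tert-butyldimethylsilyloxy)-2-phenyl-3,4-dihydro-2H-pyran-6-yl]-3,4-dimethoxycyclobut-2-en-1-one, via 6-lithiodihydropyran 24 (not isolated), via lithium alkoxide 25 (not isolated)
Conditions: MeLi, THF, −78 °C; then 11, −78 °C; then MeOTf, −78 → −20 °C
Reagents that add atoms: methyl trifluoromethanesulfonate COS(=O)(=O)C(F)(F)F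
Why: Tin–lithium exchange, regioselective 1,2-addition to the semisquarate and in situ O-methylation as in step 7; the cyclobutenone stereocentre is again inconsequential.

Step 15
Reactants: 26 4-[(2S,4R)-4-(tert-butyldimethylsilyloxy)-2-phenyl-3,4-dihydro-2H-pyran-6-yl]-3,4-dimethoxycyclobut-2-en-1-one
Product: 29 (2S,4R)-4-(tert-butyldimethylsilyloxy)-7,8-dimethoxy-2-phenylchroman-5-ol, via dienylketene 27 (not isolated), via cyclohexadienone 28 (not isolated)
Conditions: toluene (degassed), 110 °C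
Reagents that add atoms: none
Why: The same Moore ring expansion (4π opening, 6π closure of C5–C4a, tautomerisation) builds the aromatic A ring of the chromanol half with C6–H free and C2 and C4 untouched.

Step 16
Reactants: 18 (2S,4S)-4-(tert-butyldimethylsilyloxy)-7,8,8-trimethoxy-2-phenyl-3,4-dihydro-2H-chromen-5(8H)-one; 29 (2S,4R)-4-(tert-butyldimethylsilyloxy)-7,8-dimethoxy-2-phenylchroman-5-ol
Product: 30 (2S,8aS)-8a-{[(2S,4R)-4-(tert-butyldimethylsilyloxy)-7,8-dimethoxy-2-phenylchroman-5-yl]oxy}-7,8,8-trimethoxy-2-phenyl-2,3,8,8a-tetrahydro-5H-chromen-5-one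
Conditions: 29 (1.3 equiv), Cs2CO3 (20 mol %), DMF, 25 → 50 °C
Reagents that add atoms: none
Why: Proposed new method: the phenoxide of 29 should add to C8a″, the β-carbon of the C5″ enone, and the resulting C4a″ enolate should expel the allylic C4″ silanolate (E1cB), moving the double bond to C4″=C4a″ and making C8a″ an aryl ketal, the released silanolate regenerating phenoxide; the closest known reactions are SN2′ substitution of Morita–Baylis–Hillman acetates by phenols and the Ferrier transposition of glycals to 2,3-unsaturated aryl glycosides; C8a″ is set by attack on the face opposite to the C2″ phenyl and C4″ silyloxy groups (cis to each other in 18), which puts the aryloxy group axial and trans to phenyl.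

Step 17
Reactants: 30 (2S,8aS)-8a-{[(2S,4R)-4-(tert-butyldimethylsilyloxy)-7,8-dimethoxy-2-phenylchroman-5-yl]oxy}-7,8,8-trimethoxy-2-phenyl-2,3,8,8a-tetrahydro-5H-chromen-5-one
Product: 31 4-O-(tert-butyldimethylsilyl)-6″-demethoxyneocalycopterone
Conditions: BF3·OEt2 (20 mol %), CH2Cl2, −78 → −40 °C
Reagents that add atoms: none
Why: Ionisation of the C8″ dimethyl ketal gives a methoxy-stabilised cation that the electron-rich C6 of the tethered arene captures (intramolecular Friedel–Crafts alkylation, 5-exo), and the new C8″ centre is fixed because the five-membered ring can only be cis-fused to C8a″.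

Step 18
Reactants: 31 4-O-(tert-butyldimethylsilyl)-6″-demethoxyneocalycopterone
Product: 32 6″-demethoxyneocalycopterone
Conditions: Bu4NF, AcOH, THF, 0 °C → rt
Reagents that add atoms: none
Why: Buffered fluoride desilylation frees the C4 hydroxyl without touching the ketal, the enone or the tertiary methyl ether.

**Compound list**

1 | ethyl (S)-3-hydroxy-3-phenylpropanoate | CCOC(=O)C[C@H](O)c1ccccc1 | starting material
2 | tert-butyl acetate | CC(=O)OC(C)(C)C | starting material
3 | tert-butyl (S)-5-hydroxy-3-oxo-5-phenylpentanoate | CC(C)(C)OC(=O)CC(=O)C[C@H](O)c1ccccc1 | intermediate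
4 | tert-butyl (3S,5S)-3,5-dihydroxy-5-phenylpentanoate (anti) | CC(C)(C)OC(=O)C[C@@H](O)C[C@H](O)c1ccccc1 | intermediate
5 | (4S,6S)-4-hydroxy-6-phenyltetrahydro-2H-pyran-2-one (cis) | O[C@H]1C[C@@H](c2ccccc2)OC(=O)C1 | intermediate
6 | (4S,6S)-4-(tert-butyldimethylsilyloxy)-6-phenyltetrahydro-2H-pyran-2-one | CC(C)(C)[Si](C)(C)O[C@H]1C[C@@H](c2ccccc2)OC(=O)C1 | intermediate
7 | (2S,4S)-4-(tert-butyldimethylsilyloxy)-2-phenyl-3,4-dihydro-2H-pyran-6-yl diphenyl phosphate | CC(C)(C)[Si](C)(C)O[C@H]1C[C@@H](c2ccccc2)OC(OP(=O)(Oc2ccccc2)Oc2ccccc2)=C1 | intermediate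
8 | tert-butyldimethyl{[(2S,4S)-2-phenyl-6-(trimethylstannyl)-3,4-dihydro-2H-pyran-4-yl]oxy}silane | CC(C)(C)[Si](C)(C)O[C@H]1C[C@@H](c2ccccc2)OC([Sn](C)(C)C)=C1 | intermediate
9 | 3,4-dimethoxycyclobut-3-ene-1,2-dione (dimethyl squarate) | COC1=C(OC)C(=O)C1=O | starting material
10 | 4-hydroxy-2,3-dimethoxycyclobut-2-en-1-one | COC1=C(OC)C(O)C1=O | intermediate
11 | 3-methoxycyclobut-3-ene-1,2-dione | COC1=CC(=O)C1=O | intermediate
12 | [(2S,4S)-4-(tert-butyldimethylsilyloxy)-2-phenyl-3,4-dihydro-2H-pyran-6-yl]lithium | CC(C)(C)[Si](C)(C)O[C@H]1C[C@@H](c2ccccc2)OC([Li])=C1 | intermediate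
13 | lithium alkoxide of the 4-hydroxycyclobutenone adduct (cis series) | CC(C)(C)[Si](C)(C)O[C@H]1C[C@@H](c2ccccc2)OC(=C1)C1(O[Li])C(OC)=CC1=O | intermediate
14 | 4-[(2S,4S)-4-(tert-butyldimethylsilyloxy)-2-phenyl-3,4-dihydro-2H-pyran-6-yl]-3,4-dimethoxycyclobut-2-en-1-one (both epimers at the ring C4) | CC(C)(C)[Si](C)(C)O[C@H]1C[C@@H](c2ccccc2)OC(=C1)C1(OC)C(OC)=CC1=O | intermediate
15 | 4-[(2S,4S)-4-(tert-butyldimethylsilyloxy)-2-phenyl-3,4-dihydro-2H-pyran-6-yl]-3,4-dimethoxybuta-1,3-dien-1-one (dienylketene) | CC(C)(C)[Si](C)(C)O[C@H]1C[C@@H](c2ccccc2)OC(=C1)C(OC)=C(OC)C=C=O | intermediate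
16 | (2S,4S)-4-(tert-butyldimethylsilyloxy)-7,8-dimethoxy-2-phenyl-2,3,4,4a-tetrahydro-5H-chromen-5-one (C4a unspecified) | CC(C)(C)[Si](C)(C)O[C@H]1C[C@@H](c2ccccc2)OC2=C(OC)C(OC)=CC(=O)C12 | intermediate
17 | (2S,4S)-4-(tert-butyldimethylsilyloxy)-7,8-dimethoxy-2-phenylchroman-5-ol (2,4-cis) | CC(C)(C)[Si](C)(C)O[C@H]1C[C@@H](c2ccccc2)Oc2c(OC)c(OC)cc(O)c21 | intermediate
18 | (2S,4S)-4-(tert-butyldimethylsilyloxy)-7,8,8-trimethoxy-2-phenyl-3,4-dihydro-2H-chromen-5(8H)-one | CC(C)(C)[Si](C)(C)O[C@H]1C[C@@H](c2ccccc2)OC2=C1C(=O)C=C(OC)C2(OC)OC | intermediate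
19 | tert-butyl (3R,5S)-3,5-dihydroxy-5-phenylpentanoate (syn) | CC(C)(C)OC(=O)C[C@H](O)C[C@H](O)c1ccccc1 | intermediate
20 | (4R,6S)-4-hydroxy-6-phenyltetrahydro-2H-pyran-2-one (trans) | O[C@@H]1C[C@@H](c2ccccc2)OC(=O)C1 | intermediate
21 | (4R,6S)-4-(tert-butyldimethylsilyloxy)-6-phenyltetrahydro-2H-pyran-2-one | CC(C)(C)[Si](C)(C)O[C@@H]1C[C@@H](c2ccccc2)OC(=O)C1 | intermediate
22 | (2S,4R)-4-(tert-butyldimethylsilyloxy)-2-phenyl-3,4-dihydro-2H-pyran-6-yl diphenyl phosphate | CC(C)(C)[Si](C)(C)O[C@@H]1C[C@@H](c2ccccc2)OC(OP(=O)(Oc2ccccc2)Oc2ccccc2)=C1 | intermediate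
23 | tert-butyldimethyl{[(2S,4R)-2-phenyl-6-(trimethylstannyl)-3,4-dihydro-2H-pyran-4-yl]oxy}silane | CC(C)(C)[Si](C)(C)O[C@@H]1C[C@@H](c2ccccc2)OC([Sn](C)(C)C)=C1 | intermediate
24 | [(2S,4R)-4-(tert-butyldimethylsilyloxy)-2-phenyl-3,4-dihydro-2H-pyran-6-yl]lithium | CC(C)(C)[Si](C)(C)O[C@@H]1C[C@@H](c2ccccc2)OC([Li])=C1 | intermediate
25 | lithium alkoxide of the 4-hydroxycyclobutenone adduct (trans series) | CC(C)(C)[Si](C)(C)O[C@@H]1C[C@@H](c2ccccc2)OC(=C1)C1(O[Li])C(OC)=CC1=O | intermediate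
26 | 4-[(2S,4R)-4-(tert-butyldimethylsilyloxy)-2-phenyl-3,4-dihydro-2H-pyran-6-yl]-3,4-dimethoxycyclobut-2-en-1-one (both epimers at the ring C4) | CC(C)(C)[Si](C)(C)O[C@@H]1C[C@@H](c2ccccc2)OC(=C1)C1(OC)C(OC)=CC1=O | intermediate
27 | 4-[(2S,4R)-4-(tert-butyldimethylsilyloxy)-2-phenyl-3,4-dihydro-2H-pyran-6-yl]-3,4-dimethoxybuta-1,3-dien-1-one (dienylketene) | CC(C)(C)[Si](C)(C)O[C@@H]1C[C@@H](c2ccccc2)OC(=C1)C(OC)=C(OC)C=C=O | intermediate
28 | (2S,4R)-4-(tert-butyldimethylsilyloxy)-7,8-dimethoxy-2-phenyl-2,3,4,4a-tetrahydro-5H-chromen-5-one (C4a unspecified) | CC(C)(C)[Si](C)(C)O[C@@H]1C[C@@H](c2ccccc2)OC2=C(OC)C(OC)=CC(=O)C12 | intermediate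
29 | (2S,4R)-4-(tert-butyldimethylsilyloxy)-7,8-dimethoxy-2-phenylchroman-5-ol (2,4-trans) | CC(C)(C)[Si](C)(C)O[C@@H]1C[C@@H](c2ccccc2)Oc2c(OC)c(OC)cc(O)c21 | intermediate
30 | (2S,8aS)-8a-{[(2S,4R)-4-(tert-butyldimethylsilyloxy)-7,8-dimethoxy-2-phenylchroman-5-yl]oxy}-7,8,8-trimethoxy-2-phenyl-2,3,8,8a-tetrahydro-5H-chromen-5-one | COC1=CC(=O)C2=CC[C@@H](c3ccccc3)O[C@@]2(Oc3c4c(c(OC)c(OC)c3)O[C@H](c3ccccc3)C[C@H]4O[Si](C)(C)C(C)(C)C)C1(OC)OC | intermediate
31 | 4-O-(tert-butyldimethylsilyl)-6″-demethoxyneocalycopterone | COC1=CC(=O)C2=CC[C@@H](c3ccccc3)O[C@]23Oc2c4c(c(OC)c(OC)c2[C@]13OC)O[C@H](c1ccccc1)C[C@H]4O[Si](C)(C)C(C)(C)C | intermediate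
32 | 6″-demethoxyneocalycopterone | COC1=CC(=O)C2=CC[C@@H](c3ccccc3)O[C@]23Oc2c4c(c(OC)c(OC)c2[C@]13OC)O[C@H](c1ccccc1)C[C@H]4O | target

**Totals**

Total step count: 18. Longest linear sequence: 11 steps (1, 2, 3, 4, 5, 7, 8, 9, 16, 17, 18).

**Steps most likely to fail**

Step 16. Conjugate addition of a hindered phenoxide to the fully substituted C8a″ may be outrun by alkoxy exchange at C7″, or may stall before the silanolate is expelled. The fallback uses known chemistry and makes the carbon–carbon bond first. Phenol 17 is oxidised with (NH4)2Ce(NO3)6 in aqueous MeCN to (2S,4S)-4-(tert-butyldimethylsilyloxy)-7-methoxy-2-phenyl-3,4-dihydro-2H-chromene-5,8-dione F1. Phenol 29 is converted (MOMCl, iPr2NEt) into its methoxymethyl ether F2, which is lithiated at C6 between the two oxygen substituents (n-BuLi, THF, 0 °C) and added at −78 °C to the C8″ carbonyl of F1 (the C5″ carbonyl is a doubly vinylogous ester). MeOTf traps the alkoxide as the 8″-aryl-8″-methoxy dienone F3, formed as both C8″ epimers. ZnBr2/n-PrSH removes the methoxymethyl group to give the free phenol F4. Cs2CO3 in DMF then closes the ketal by intramolecular oxa-Michael addition to C8a″ with loss of the C4″ silanolate, and the epimer with the aryl group anti to the C4″ silyloxy group should give 31, where the route is rejoined. C8″ is not controlled in this variant and the epimers have to be separated.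

Step 17. The Lewis acid may ionise the aryl ketal at C8a″ instead of the C8″ dimethyl ketal, which would let the arene migrate from oxygen to carbon, or it may ionise the benzylic C4 silyl ether. The fallback sets out from 30: the dimethyl ketal is hydrolysed selectively (oxalic acid on wet silica gel) to the C8″ ketone F5. A chelating Lewis acid (TiCl4, CH2Cl2, −78 °C) then promotes Friedel–Crafts hydroxyalkylation of C6 by this ketone to the tertiary alcohol F6, which is O-methylated (NaH, MeI, DMF) to 31.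

Step 12. The potassium enolate of 21 carries an axial β-silyloxy group and may undergo β-elimination to the unsaturated lactone before it is phosphorylated. The fallback sets out from 21 and avoids a lactone enolate: iBu2AlH (CH2Cl2, −78 °C) reduces 21 to (4R,6S)-4-(tert-butyldimethylsilyloxy)-6-phenyltetrahydro-2H-pyran-2-ol F7. Mesylation and elimination (MsCl, Et3N) give (2S,4R)-4-(tert-butyldimethylsilyloxy)-2-phenyl-3,4-dihydro-2H-pyran F8. Direct C6 lithiation with t-BuLi (THF, −78 → 0 °C) then gives 24, which enters step 14 and leads to 26; competing deprotonation of the benzylic C2–H has to be watched here.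

Further compounds
F1 | step 16 | (2S,4S)-4-(tert-butyldimethylsilyloxy)-7-methoxy-2-phenyl-3,4-dihydro-2H-chromene-5,8-dione | CC(C)(C)[Si](C)(C)O[C@H]1C[C@@H](c2ccccc2)OC2=C1C(=O)C=C(OC)C2=O
F2 | step 16 | (2S,4R)-4-(tert-butyldimethylsilyloxy)-7,8-dimethoxy-5-(methoxymethoxy)-2-phenylchroman | CC(C)(C)[Si](C)(C)O[C@@H]1C[C@@H](c2ccccc2)Oc2c(OC)c(OC)cc(OCOC)c21
F3 | step 16 | (2S,4S)-4-(tert-butyldimethylsilyloxy)-8-[(2S,4R)-4-(tert-butyldimethylsilyloxy)-7,8-dimethoxy-5-(methoxymethoxy)-2-phenylchroman-6-yl]-7,8-dimethoxy-2-phenyl-3,4-dihydro-2H-chromen-5(8H)-one (both C8 epimers) | CC(C)(C)[Si](C)(C)O[C@H]1C[C@@H](c2ccccc2)OC2=C1C(=O)C=C(OC)C2(OC)c1c(OCOC)c2c(c(OC)c1OC)O[C@H](c1ccccc1)C[C@H]2O[Si](C)(C)C(C)(C)C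
F4 | step 16 | (2S,4S)-4-(tert-butyldimethylsilyloxy)-8-[(2S,4R)-4-(tert-butyldimethylsilyloxy)-5-hydroxy-7,8-dimethoxy-2-phenylchroman-6-yl]-7,8-dimethoxy-2-phenyl-3,4-dihydro-2H-chromen-5(8H)-one (both C8 epimers) | CC(C)(C)[Si](C)(C)O[C@H]1C[C@@H](c2ccccc2)OC2=C1C(=O)C=C(OC)C2(OC)c1c(O)c2c(c(OC)c1OC)O[C@H](c1ccccc1)C[C@H]2O[Si](C)(C)C(C)(C)C
F5 | step 17 | (2S,8aS)-8a-{[(2S,4R)-4-(tert-butyldimethylsilyloxy)-7,8-dimethoxy-2-phenylchroman-5-yl]oxy}-7-methoxy-2-phenyl-2,3-dihydro-5H-chromene-5,8(8aH)-dione | COC1=CC(=O)C2=CC[C@@H](c3ccccc3)O[C@@]2(Oc3c4c(c(OC)c(OC)c3)O[C@H](c3ccccc3)C[C@H]4O[Si](C)(C)C(C)(C)C)C1=O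
F6 | step 17 | 8″-O-demethyl derivative of 31 (tertiary C8″ alcohol) | COC1=CC(=O)C2=CC[C@@H](c3ccccc3)O[C@]23Oc2c4c(c(OC)c(OC)c2[C@]13O)O[C@H](c1ccccc1)C[C@H]4O[Si](C)(C)C(C)(C)C
F7 | step 12 | (4R,6S)-4-(tert-butyldimethylsilyloxy)-6-phenyltetrahydro-2H-pyran-2-ol (both anomers) | CC(C)(C)[Si](C)(C)O[C@@H]1C[C@@H](c2ccccc2)OC(O)C1
F8 | step 12 | (2S,4R)-4-(tert-butyldimethylsilyloxy)-2-phenyl-3,4-dihydro-2H-pyran | CC(C)(C)[Si](C)(C)O[C@@H]1C[C@@H](c2ccccc2)OC=C1
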